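**Plan**

1. Retrosynthesis: the C8 bromide and C9 carbinol of ring A go back to the enol acetate C8=C9–OAc. The ring A bond C7–C8 is then cut together with one C–H bond of a C7 methyl group, which opens ring A to an isopropenyl group and a pent-1-en-4-yn-2-yl group on C6 of a ring B cyclohexanone. The ring B chlorohydrin goes back to an α-methylene ketone, the two arms to one isopropenyl group and one ester, and C6 to a conjugate addition onto a commercial enone.
2. Forward order: ring B is bought as enone 1 and the quaternary carbon C6 is set first. The two arms are then built, ring B is oxidised at C3, and ring A is closed last at C7–C8, then brominated and reduced.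
3. Enabling feature: C7 carries two methyl groups and lies between spiro C6 and C8, and C8/C9 are at the oxidation level of a ketone enol. C7 can therefore start as the internal carbon of an isopropenyl group on C6 and C8–C9 as a terminal alkyne. Alkene insertion into an alkenyl–palladium bond then gives a neopentyl alkylpalladium without β-hydrogen, which can only be protonated to the second methyl group.
4. Stereochemistry: C6 comes from the chiral copper catalyst (step 1). C3 comes from axial epoxide closure in a ring B chair locked by the equatorial carbinol arm (step 8). C8 comes from bromination and equilibration to the equatorial bromide in the ring A chair that the sp2 carbon C2 of ring B dictates (step 12). C9 comes from equatorial hydride delivery (step 13).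

Key step: step 11

Remark: locants C1–C11 in the comments are those of the target (ring B = C1–C6 with the ketone at C2 and the carbinol at C3; ring A = C6–C11 with C7 gem-dimethyl, C8 Br, C9 OH, C11 methylidene). Compounds 1, 2 and 6 are taken as purchased (2 and 6 as THF solutions).

**Route**

Step 1
Reactants: 1 methyl 3-oxocyclohex-1-ene-1-carboxylate; 2 prop-1-en-2-ylmagnesium bromide
Product: 3 methyl (1R)-3-oxo-1-(prop-1-en-2-yl)cyclohexane-1-carboxylate
Conditions: 2, Me2AlCl, Et2O, 0 °C; then 1, Cu(OTf)2 (5 mol %), chiral binaphthol-derived phosphoramidite ligand (10 mol %, the enantiomer that leads to the R product), Et2O, −30 °C; aq. NH4Cl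
Reagents that add atoms: none
Why: Copper-catalysed asymmetric conjugate addition of an alkenylalane to a β-substituted cyclohexenone (the β-ester makes the acceptor more reactive) should create the quaternary carbon, the chiral ligand on copper choosing the enone face so that the future spiro carbon C6 is R.

Step 2
Reactants: 3 methyl (1R)-3-oxo-1-(prop-1-en-2-yl)cyclohexane-1-carboxylate
Product: 4 methyl (7R)-7-(prop-1-en-2-yl)-1,4-dioxaspiro[4.5]decane-7-carboxylate
Conditions: HOCH2CH2OH, TsOH (cat.), benzene, reflux, water separator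
Reagents that add atoms: ethane-1,2-diol, OCCO
Why: Acid-catalysed ketalisation masks the ring B ketone for the organolithium step; the quaternary centre cannot enolise and stays intact.

Step 3
Reactants: 4 methyl (7R)-7-(prop-1-en-2-yl)-1,4-dioxaspiro[4.5]decane-7-carboxylate
Product: 5 methyl (7R)-7-(3-chloroprop-1-en-2-yl)-1,4-dioxaspiro[4.5]decane-7-carboxylate
Conditions: Ca(OCl)2, solid CO2, CH2Cl2–H2O, 0 °C
Reagents that add atoms: calcium hypochlorite, [Ca+2].[O-]Cl.[O-]Cl
Why: Ene-type allylic chlorination with hypochlorous acid puts chlorine on the terminal carbon and moves the double bond to the former methyl group, the only allylic hydrogens being those of the methyl group because the ring carbon is quaternary; no stereocentre is formed.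

Step 4
Reactants: 5 methyl (7R)-7-(3-chloroprop-1-en-2-yl)-1,4-dioxaspiro[4.5]decane-7-carboxylate; 6 ethynylmagnesium bromide
Product: 7 methyl (7R)-7-(pent-1-en-4-yn-2-yl)-1,4-dioxaspiro[4.5]decane-7-carboxylate
Conditions: CuI (10 mol %), THF, 0 °C to rt
Reagents that add atoms: none
Why: Copper-catalysed coupling of an allylic chloride with an alkynyl Grignard reagent gives the skipped enyne; SN2 and SN2' attack on the symmetrical 2-substituted allyl unit lead to the same product, and the neopentyl ester is too hindered to compete.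

Step 5
Reactants: 7 methyl (7R)-7-(pent-1-en-4-yn-2-yl)-1,4-dioxaspiro[4.5]decane-7-carboxylate
Product: 8 2-[(7R)-7-(pent-1-en-4-yn-2-yl)-1,4-dioxaspiro[4.5]decan-7-yl]propan-2-ol
Conditions: MeLi (4 equiv), Et2O–THF, −78 to 0 °C; aq. NH4Cl
Reagents that add atoms: methyllithium, [Li]C
Why: Double addition of the organolithium to the ester (one further equivalent is used up by the alkyne C–H) gives the tertiary carbinol whose carbon becomes C7 with its two methyl groups; no stereocentre is formed.

Step 6
Reactants: 8 2-[(7R)-7-(pent-1-en-4-yn-2-yl)-1,4-dioxaspiro[4.5]decan-7-yl]propan-2-ol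
Product: 9 (3R)-3-(2-hydroxypropan-2-yl)-3-(pent-1-en-4-yn-2-yl)cyclohexan-1-one
Conditions: PPTS, acetone–H2O, 50 °C
Reagents that add atoms: water, O
Why: Mild acid-catalysed ketal hydrolysis frees the ring B ketone without ionising the tertiary alcohol.

Step 7
Reactants: 9 (3R)-3-(2-hydroxypropan-2-yl)-3-(pent-1-en-4-yn-2-yl)cyclohexan-1-one
Product: 10 (5R)-5-(2-hydroxypropan-2-yl)-2-methylidene-5-(pent-1-en-4-yn-2-yl)cyclohexan-1-one
Conditions: (CH2O)n, i-Pr2NH·CF3CO2H (1 equiv), CF3CO2H (10 mol %), THF, reflux
Reagents that add atoms: formaldehyde (as paraformaldehyde), C=O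
Why: Mannich condensation with formaldehyde followed by β-elimination of the amine (one-pot α-methylenation) should occur at the unhindered α-methylene (future C3), the other α-carbon being neopentyl.

Step 8
Reactants: 10 (5R)-5-(2-hydroxypropan-2-yl)-2-methylidene-5-(pent-1-en-4-yn-2-yl)cyclohexan-1-one
Product: 11 (3R,6R)-6-(2-hydroxypropan-2-yl)-6-(pent-1-en-4-yn-2-yl)-1-oxaspiro[2.5]octan-4-one
Conditions: 30% aq. H2O2, NaOH (0.3 equiv), MeOH, 0 °C
Reagents that add atoms: hydrogen peroxide, OO
Why: Weitz–Scheffer (nucleophilic) epoxidation touches only the enone; in the chair locked by the equatorial 2-hydroxypropan-2-yl group the enolate carbon should close onto oxygen axially, the boat-like alternative being blocked by the axial alkenyl arm, so the epoxide oxygen ends cis to the carbinol arm (3R).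

Step 9
Reactants: 11 (3R,6R)-6-(2-hydroxypropan-2-yl)-6-(pent-1-en-4-yn-2-yl)-1-oxaspiro[2.5]octan-4-one
Product: 12 (3R,6S)-6-(pent-1-en-4-yn-2-yl)-6-(prop-1-en-2-yl)-1-oxaspiro[2.5]octan-4-one
Conditions: Burgess reagent (MeO2C–N(−)–SO2–N(+)Et3), THF, 50 °C
Reagents that add atoms: none
Why: Burgess dehydration (syn elimination of the sulfamate ester) of the tertiary alcohol can only remove a methyl hydrogen because the neighbouring carbon is quaternary, giving the isopropenyl group; the epoxy ketone is inert and the descriptor at the quaternary carbon changes only by priority.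

Step 10
Reactants: 12 (3R,6S)-6-(pent-1-en-4-yn-2-yl)-6-(prop-1-en-2-yl)-1-oxaspiro[2.5]octan-4-one
Product: 13 (2S,5S)-2-(chloromethyl)-2-hydroxy-5-(pent-1-en-4-yn-2-yl)-5-(prop-1-en-2-yl)cyclohexan-1-one
Conditions: HCl (1.1 equiv, 1 M in Et2O), CH2Cl2, −40 to 0 °C
Reagents that add atoms: hydrogen chloride, Cl
Why: Acid-mediated opening of the α-keto spiro-epoxide by SN2 attack of chloride at the primary carbon leaves the C–O bond of the tertiary carbinol and its configuration untouched (the descriptor becomes S by priority only).

Step 11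
Reactants: 13 (2S,5S)-2-(chloromethyl)-2-hydroxy-5-(pent-1-en-4-yn-2-yl)-5-(prop-1-en-2-yl)cyclohexan-1-one
Product: 14 (3S,6R)-3-(chloromethyl)-3-hydroxy-7,7-dimethyl-11-methylidene-2-oxospiro[5.5]undec-8-en-9-yl acetate
Conditions: Pd(OAc)2 (5 mol %), 2,2'-bipyridine (6 mol %), AcOH, 80 °C
Reagents that add atoms: acetic acid, CC(=O)O
Why: Proposed new method: Pd(OAc)2 activates the terminal alkyne and acetate adds anti and in the Markovnikov sense to the internal carbon (future C9), so divalent palladium ends on the terminal carbon (future C8) cis to the tether; this (E)-2-acetoxyalkenylpalladium inserts the isopropenyl group syn, forging C8–C7 and a neopentyl alkylpalladium that has no β-hydrogen and is protonated by AcOH to the second methyl group with return of Pd(OAc)2. The closest known reaction type is the divalent-palladium-catalysed trans-acetoxypalladation/alkene insertion/protodepalladation cyclisation of 1,6-enynes, so far used with internal alkynes, activated alkenes and five-membered ring closure through the proximal alkyne carbon. Ring A closes by 6-exo-trig carbopalladation of the isopropenyl group, both alkyne carbons ending inside the ring. No new stereocentre arises (C7 carries two methyl groups, C8 and C9 are sp2) and C3 and C6 are not touched. The step needs Markovnikov and trans addition of acetate, which the alkyl-substituted terminal alkyne and the acetate-rich medium should secure, and insertion of the isopropenyl group instead of the C11 methylidene, which could react only through a four-membered or 5-endo transition state. Bipyridine is added to suppress β-hydride pathways and to favour protonolysis of the carbon–palladium bond.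

Step 12
Reactants: 14 (3S,6R)-3-(chloromethyl)-3-hydroxy-7,7-dimethyl-11-methylidene-2-oxospiro[5.5]undec-8-en-9-yl acetate
Product: 16 (3S,6R,8R)-8-bromo-3-(chloromethyl)-3-hydroxy-7,7-dimethyl-11-methylidenespiro[5.5]undecane-2,9-dione, via tributylstannyl enolate 15 (not isolated)
Conditions: Bu3SnOMe (2.2 equiv), THF, 40 °C; NBS (1.05 equiv), −40 °C; Et3N (cat.), 0 °C; aq. KF
Reagents that add atoms: N-bromosuccinimide, BrN1C(=O)CCC1=O
Why: Transesterification of the enol acetate with the tin alkoxide gives the regiodefined tin enolate, which NBS should brominate at C8 far faster than it attacks the C11 methylidene (enolate α-halogenation); the 8R bromide is equatorial in the ring A chair whose C11 methylidene leans over the sp2 carbon C2 of ring B instead of an axial C–H, so it should be the stable epimer and the one reached on base-catalysed equilibration through the C8 enolate.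

Step 13
Reactants: 16 (3S,6R,8R)-8-bromo-3-(chloromethyl)-3-hydroxy-7,7-dimethyl-11-methylidenespiro[5.5]undecane-2,9-dione
Product: 17 (3S,6R,8R,9S)-8-bromo-3-(chloromethyl)-3,9-dihydroxy-7,7-dimethyl-11-methylidenespiro[5.5]undecan-2-one
Conditions: LiBH(s-Bu)3 (1.2 equiv), THF, −78 °C; aq. NH4Cl
Reagents that add atoms: none
Why: Diastereoselective ketone reduction: the bulky borohydride should reach the α-bromo ketone only from the equatorial side (the axial methyl on C7 blocks the axial path), giving the axial 9S alcohol cis to bromine, while the ring B ketone, flanked by the quaternary carbinol carbon and a neopentyl methylene, should not react at −78 °C.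

**Compound list**

1 | methyl 3-oxocyclohex-1-ene-1-carboxylate | COC(=O)C1=CC(=O)CCC1 | starting material
2 | prop-1-en-2-ylmagnesium bromide | CC(=C)[Mg]Br | starting material
3 | methyl (1R)-3-oxo-1-(prop-1-en-2-yl)cyclohexane-1-carboxylate | COC(=O)[C@]1(C(C)=C)CCCC(=O)C1 | intermediate
4 | methyl (7R)-7-(prop-1-en-2-yl)-1,4-dioxaspiro[4.5]decane-7-carboxylate | COC(=O)[C@]1(C(C)=C)CCCC2(OCCO2)C1 | intermediate
5 | methyl (7R)-7-(3-chloroprop-1-en-2-yl)-1,4-dioxaspiro[4.5]decane-7-carboxylate | COC(=O)[C@]1(C(=C)CCl)CCCC2(OCCO2)C1 | intermediate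
6 | ethynylmagnesium bromide | C#C[Mg]Br | starting material
7 | methyl (7R)-7-(pent-1-en-4-yn-2-yl)-1,4-dioxaspiro[4.5]decane-7-carboxylate | COC(=O)[C@]1(C(=C)CC#C)CCCC2(OCCO2)C1 | intermediate
8 | 2-[(7R)-7-(pent-1-en-4-yn-2-yl)-1,4-dioxaspiro[4.5]decan-7-yl]propan-2-ol | CC(C)(O)[C@]1(C(=C)CC#C)CCCC2(OCCO2)C1 | intermediate
9 | (3R)-3-(2-hydroxypropan-2-yl)-3-(pent-1-en-4-yn-2-yl)cyclohexan-1-one | CC(C)(O)[C@]1(C(=C)CC#C)CCCC(=O)C1 | intermediate
10 | (5R)-5-(2-hydroxypropan-2-yl)-2-methylidene-5-(pent-1-en-4-yn-2-yl)cyclohexan-1-one | CC(C)(O)[C@]1(C(=C)CC#C)CCC(=C)C(=O)C1 | intermediate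
11 | (3R,6R)-6-(2-hydroxypropan-2-yl)-6-(pent-1-en-4-yn-2-yl)-1-oxaspiro[2.5]octan-4-one | CC(C)(O)[C@]1(C(=C)CC#C)CC[C@@]2(CO2)C(=O)C1 | intermediate
12 | (3R,6S)-6-(pent-1-en-4-yn-2-yl)-6-(prop-1-en-2-yl)-1-oxaspiro[2.5]octan-4-one | C=C(C)[C@]1(C(=C)CC#C)CC[C@@]2(CO2)C(=O)C1 | intermediate
13 | (2S,5S)-2-(chloromethyl)-2-hydroxy-5-(pent-1-en-4-yn-2-yl)-5-(prop-1-en-2-yl)cyclohexan-1-one | C=C(C)[C@]1(C(=C)CC#C)CC[C@@](O)(CCl)C(=O)C1 | intermediate
14 | (3S,6R)-3-(chloromethyl)-3-hydroxy-7,7-dimethyl-11-methylidene-2-oxospiro[5.5]undec-8-en-9-yl acetate | C=C1CC(OC(C)=O)=CC(C)(C)[C@@]12CC[C@@](O)(CCl)C(=O)C2 | intermediate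
15 | tributyl{[(3S,6R)-3-(chloromethyl)-3-hydroxy-7,7-dimethyl-11-methylidene-2-oxospiro[5.5]undec-8-en-9-yl]oxy}stannane | C=C1CC(O[Sn](CCCC)(CCCC)CCCC)=CC(C)(C)[C@@]12CC[C@@](O)(CCl)C(=O)C2 | intermediate
16 | (3S,6R,8R)-8-bromo-3-(chloromethyl)-3-hydroxy-7,7-dimethyl-11-methylidenespiro[5.5]undecane-2,9-dione | C=C1CC(=O)[C@H](Br)C(C)(C)[C@@]12CC[C@@](O)(CCl)C(=O)C2 | intermediate
17 | (3S,6R,8R,9S)-8-bromo-3-(chloromethyl)-3,9-dihydroxy-7,7-dimethyl-11-methylidenespiro[5.5]undecan-2-one | C=C1C[C@H](O)[C@H](Br)C(C)(C)[C@@]12CC[C@@](O)(CCl)C(=O)C2 | target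

**Step count and risks**

Total step count: 13. Longest linear sequence: 13 steps (1 to 17).

Steps most likely to fail:

Step 11 (Proposed new method). The alkenylpalladium may be protonated before it inserts the alkene. Reversible acetoxypalladation may also leak through the anti-Markovnikov regioisomer into five-membered ring closure, and protonolysis of the neopentyl alkylpalladium may be slow. The fallback uses known reaction types, sets out from 11 and comes back at 16. Chloride opening of the epoxide of 11 under the conditions of step 10 should give (2S,5R)-2-(chloromethyl)-2-hydroxy-5-(2-hydroxypropan-2-yl)-5-(pent-1-en-4-yn-2-yl)cyclohexan-1-one F1. NBS in MeCN at 0 °C should then cause 6-exo-dig bromoetherification of the alkyne by the tertiary hydroxyl of the 2-hydroxypropan-2-yl group (anti addition, haloetherification of an alkynol), giving (3E,6R,9S)-3-(bromomethylidene)-9-(chloromethyl)-9-hydroxy-1,1-dimethyl-5-methylidene-2-oxaspiro[5.5]undecan-8-one F2. Me2AlCl in CH2Cl2 at −78 °C should ionise the tertiary C–O bond of this cyclic enol ether, and the aluminium bromo-enolate should be alkylated at carbon by the tertiary cation within the ion pair (Lewis-acid 1,3 O-to-C rearrangement of the Petasis–Ferrier type). This closes ring A at C7–C8 with bromine already on C8 and gives 16.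

Step 1. Enantioface discrimination may be low for this alkenyl nucleophile, and 1,2-addition of the alane may compete. The fallback sets out from 1 and 2 and comes back at 3. Racemic copper-catalysed conjugate addition of 2 (CuBr·SMe2, 10 mol %, THF, −40 °C) should give racemic methyl 3-oxo-1-(prop-1-en-2-yl)cyclohexane-1-carboxylate F3. This is resolved by preparative chromatography on a chiral stationary phase; the R enantiomer is 3, and methyl (1S)-3-oxo-1-(prop-1-en-2-yl)cyclohexane-1-carboxylate F4 is set aside.

Step 13. The ring B carbonyl may be reduced as well, or hydride may be delivered to the wrong face of C9. The fallback sets out from 16 and comes back at 17. Silylation of the tertiary hydroxyl (Me3SiOTf, 2,6-lutidine, CH2Cl2, −78 °C) should give (3S,6R,8R)-8-bromo-3-(chloromethyl)-7,7-dimethyl-11-methylidene-3-[(trimethylsilyl)oxy]spiro[5.5]undecane-2,9-dione F5, in which the ring B carbonyl is shielded. Reduction with LiBH(s-Bu)3 as in step 13 should give (3S,6R,8R,9S)-8-bromo-3-(chloromethyl)-9-hydroxy-7,7-dimethyl-11-methylidene-3-[(trimethylsilyl)oxy]spiro[5.5]undecan-2-one F6. Desilylation with dilute AcOH in aqueous THF gives 17.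

Further compounds
F1 | step 11 | (2S,5R)-2-(chloromethyl)-2-hydroxy-5-(2-hydroxypropan-2-yl)-5-(pent-1-en-4-yn-2-yl)cyclohexan-1-one | CC(C)(O)[C@]1(C(=C)CC#C)CC[C@@](O)(CCl)C(=O)C1
F2 | step 11 | (3E,6R,9S)-3-(bromomethylidene)-9-(chloromethyl)-9-hydroxy-1,1-dimethyl-5-methylidene-2-oxaspiro[5.5]undecan-8-one | Br/C=C1\CC(=C)[C@]2(CC[C@@](O)(CCl)C(=O)C2)C(C)(C)O1
F3 | step 1 | racemic methyl 3-oxo-1-(prop-1-en-2-yl)cyclohexane-1-carboxylate | COC(=O)C1(C(C)=C)CCCC(=O)C1
F4 | step 1 | methyl (1S)-3-oxo-1-(prop-1-en-2-yl)cyclohexane-1-carboxylate | COC(=O)[C@@]1(C(C)=C)CCCC(=O)C1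
F5 | step 13 | (3S,6R,8R)-8-bromo-3-(chloromethyl)-7,7-dimethyl-11-methylidene-3-[(trimethylsilyl)oxy]spiro[5.5]undecane-2,9-dione | C=C1CC(=O)[C@H](Br)C(C)(C)[C@@]12CC[C@@](O[Si](C)(C)C)(CCl)C(=O)C2
F6 | step 13 | (3S,6R,8R,9S)-8-bromo-3-(chloromethyl)-9-hydroxy-7,7-dimethyl-11-methylidene-3-[(trimethylsilyl)oxy]spiro[5.5]undecan-2-one | C=C1C[C@H](O)[C@H](Br)C(C)(C)[C@@]12CC[C@@](O[Si](C)(C)C)(CCl)C(=O)C2
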